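All runs were computed from invented constants, noise included.

**Early times.** At 1.33 h the south-west run holds 44.1% left-handed and 44.7% right-handed substrate, a gap inside the scatter of 1 percentage point. At 10.0 h the same run shows 24.4% against 32.3%, so there the gap has opened. You want the flask below, charged between the two earlier runs.

| flask | left-handed substrate | right-handed substrate | gas | remark | time |
|---|---|---|---|---|---|
| south-west | 0.0067 M | 0.0067 M | 5 mM (held) | run made earlier |  |
| south-east | 0.015 M | 0.015 M | 5 mM (held) | run made earlier |  |
| flask | 0.010 M | 0.010 M | 5.0 mM (held) |  | 8.0 h |

- south-west (time / h: left-handed substrate / %, right-handed substrate / %): 1.33: 44.1, 44.7; 3.00: 39.4, 39.5; 4.00: 35.4, 38.1; 6.00: 30.7, 35.4; 8.00: 29.3, 31.5; 10.0: 24.4, 32.3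
- south-east (time / h: left-handed substrate / %, right-handed substrate / %): 1.33: 44.8, 44.3; 3.00: 37.3, 40.9; 4.00: 35.9, 37.0; 6.00: 30.5, 35.1; 8.00: 30.2, 32.1; 10.0: 25.8, 31.1

(readings scatter by 1 percentage point)

- reagent is single-handed; left-handed substrate and right-handed substrate are mirror images of each other, charged as a racemate, each of them at the stated concentration
- at the start none of the gas is in solution
- what has gone into achiral form counts as reacted
- an excess is the difference of the two amounts in percent of their sum
- an excess is below zero if the other one leads
- the handed part of reagent does not stay in what it makes, so the products of the two hands are mirror images too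

1. part of the left-handed substrate and right-handed substrate charged together that has reacted at 8.0 h
2. excess of left-handed product over right-handed product in the product at 8.0 h
3. excess of right-handed substrate over left-handed substrate among what is left of the two at 8.0 h

**Substrate charge.** By hand: if each substrate is lost in proportion to its own concentration (pseudo-first-order behaviour), percent curves do not move with the charge, and the flask follows the earlier runs. The readings agree: at 10.0 h the substrates left stand at 56.7% in the south-west run and 56.9% in the south-east run. The mean of the readings at 8.00 h gives me c = 38.4% for the flask.

**Reaction time.** Take the hand drain 0.150: the natural logarithm of c(right-handed substrate) over c(left-handed substrate), here read at 10.0 h in both runs and scaled to 8.0 h. A first-order loss common to both hands cancels in it. By hand: if whatever discriminates builds up steadily from nothing, the drain grows as the square of time, and that is the scaling used. It is a reading and carries the scatter. As an excess of right-handed substrate it gives me 7.46% for the flask. The readings show substrates and not product, so I put no number on eP.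

**The forecast.** It gives c = 38.7%, eS = 7% and eP = 16%, and it calls the excess in the product “higher, though by an uncertain amount”. Its eS is a little below my value, and on eP it commits where I do not.

**The result.**

    reagent + left-handed substrate → left-handed product (k = 24.0 M⁻¹ h⁻¹)
    reagent + right-handed substrate → right-handed product (k = 0.310 M⁻¹ h⁻¹)
    left-handed substrate ⇌ achiral form (K = 1.40, k = 0.0930 h⁻¹)
    right-handed substrate ⇌ achiral form (K = 1.40, k = 0.0930 h⁻¹)
    left-handed product ⇌ right-handed product (k = 0.140 h⁻¹)
    reagent → decomposition product (k = 1.70 × 10⁻⁴ h⁻¹)
    gas ⇌ reagent, rate k7*(csat - [reagent]) (kL = 0.0750 h⁻¹)

The flask gives c = 39.0%, eS = 6.77% and eP = 45.3%, which is 29 points above the forecast. At 8.00 h the flask holds more achiral form, 33.3%, than product, 4.11% left-handed and 1.55% right-handed. Scaled by the square of time to 0.800 h, the hand drain gives an estimated excess of right-handed substrate of 0.0750% for the flask, which stood at 0.131%.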